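(All runs stem from a simulated flask with made-up constants; scatter was added.)

Count the spare.

| flask | Za | Zd | remark | time |
|---|---|---|---|---|
| north-east | 0.067 M | 0.10 M | run made earlier |  |
| east | 0.15 M | 0.10 M | run made earlier |  |
| west | 0.10 M | 0.20 M | run made earlier |  |
| flask | 0.10 M | 0.100 M |  | 25 min |

- north-east (time / min: Ze / %, Za / %): 1.50: 2.1, 97.3; 3.00: 6.6, 93.5; 6.00: 15.8, 84.2; 10.0: 27.8, 72.9; 20.0: 48.3, 50.1
- east (time / min: Ze / %, Za / %): 4.00: 9.1, 90.7; 8.00: 20.3, 79.1; 12.0: 30.5, 69.4; 15.0: 36.4, 63.2; 20.0: 43.1, 56.2
- west (time / min: Ze / %, Za / %): 2.00: 3.7, 96.2; 5.00: 12.3, 87.7; 10.0: 25.5, 73.4; 15.0: 38.4, 61.6; 20.0: 47.7, 50.8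

(scatter of a reading: 0.3 percentage points)

- Ze present at 25 min, in percent of the Za charged
- Za present at 25 min, in percent of the Za charged
- concentration of Zb at 25 min, in M

- Zd is a solid; its amount is given per volume of the solution
- the numbers in the tables scatter by 0.3 percentage points (one standard deviation)
- at the start none of Zd is in solution

1. Main step first. Za is taken as consumed one for one by Zb, with Zb on a plateau, which makes the decay pseudo-first-order in Za. The west run shares the flask's Za, and its readings give a fall of 0.0353 /min. Carried on from its 15.0 min reading, this leaves the flask 43.3% Za at 25 min.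

2. Next, the end of the solid. The spare is the Zd not yet taken up by Za, as a fraction of the Za charged. The flask's charge ratio, Zd per Za, is 1.00. The east tail, taken as past its solid, is divided by its spare and scaled to the flask's charge, giving 0.0594 /min per unit of spare. The plateau then corresponds to a spare of 59.5%. At this ratio the flask's spare equals its Za fraction, and this reckoning brings that fraction down to the plateau's spare near 16.0 min. Second-order decay from there gives 45.1% Za, more than step 1 gave. The spare at 25 min is therefore 45.1%: Zd charged per Za charged, minus the fraction of Za consumed.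

3. Then the rest. At 20.0 min the west run's Za and Ze fall short of the charge by 1.50%, more than the scatter. Taking that gap off the Ze and off the spare, this reckoning puts the flask at 53.4% Ze and 0.0436 M Zb.

4. The forecast gives 54.7% Ze, 45% Za and 0.045 M Zb, on the ground “After that [Za] ≈ [Zb]”. Its Za stands close to the 45.1% reckoned here.

5. The flask gives 53.7% Ze, 44.3% Za and 0.0315 M Zb, so the forecast's Zb is 1.43 times the flask's.

    Zb + Ze → Zf (k = 0.00110 /M/s)
    Za + Zb → Ze (k = 0.0140 /M/s)
    Zd ⇌ Zb, rate k3*(cs3 - [Zb]) while solid is left; crystals form when [Zb] > cs3 (solubility = 47.0 mM, k = 0.0120 /s)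
    Zb ⇌ Zc (K = 0.380, k = 3.30 × 10⁻⁴ /s)

The flask's spare, from its Za, is 44.3% against 45.1% reckoned. As fractions of the Za charged, the flask holds Zb at 31.5%, Zc at 10.8% and Zf at 1.98%, with 0% of its Zd left. The neighbour flask is charged with 0.060 M Zd, making Zd the limiting reagent, and keeps 59.3% Za with 0% of its Zd left. Its spare is 19.3%, and its Zb is 12.2% of the Za charged, its Zc 6.12% and its Zf 0.898%.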